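The cyclohexane ring is opened at C2–C3 and C4–C5, the bonds on either side of the vicinal C3(H)Br–C4(CH3)Cl pair, which lies 1,4 to the side-chain carbon C1: with a C1=C6 alkene added, this ring is a Diels–Alder retron. One catalytic enantioselective cycloaddition of a 2-substituted butadiene (acetate arm at the future C1) with (E)-3-bromo-2-methylacrolein forms both bonds, sets the quaternary C4 and C3 (methyl cis to bromine from the alkene geometry, absolute sense from the catalyst); the formyl group is a masked chloride (Baeyer–Villiger oxidation, bromonium-assisted substitution). The bromodihydropyran is then grown from the acetate arm.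

Key step: step 3

Remark: the carbon alpha to the carbonyl group in 14–19 (the future C5 of the pyran) is formed without control and becomes sp2 in the last step; these compounds are carried as epimer pairs and that center is left undefined in their SMILES.

Step 1
Reactants: 1 methacrolein
Product: 3 (E)-3-bromo-2-methylprop-2-enal, via 2,3-dibromo-2-methylpropanal 2 (not isolated)
Conditions: Br2, CH2Cl2, 0 °C; then Et3N, 0 °C to rt
Reagents that add atoms: bromine, BrBr
Why: Bromination of the alkene followed by dehydrobromination (the alpha carbon is quaternary, so only a CH2Br hydrogen can be lost) should give the conjugated bromoenal as the more stable E isomer, with bromine trans to the formyl group and cis to the methyl group.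

Step 2
Reactants: 4 buta-2,3-dien-1-ol; 5 trimethyl orthoacetate
Product: 7 methyl 3-methylidenepent-4-enoate, via allenylmethyl ketene acetal 6 (not isolated)
Conditions: EtCO2H (cat.), 130 °C, MeOH distilled off
Reagents that add atoms: none
Why: Acid-catalysed exchange gives the mixed ketene acetal 6, whose [3,3]-sigmatropic rearrangement (Johnson–Claisen) joins the acetate carbon to the central allene carbon and so delivers the 2-substituted 1,3-diene without creating a stereocenter.

Step 3
Reactants: 7 methyl 3-methylidenepent-4-enoate; 3 (E)-3-bromo-2-methylprop-2-enal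
Product: 8 methyl 2-[(4R,5S)-5-bromo-4-formyl-4-methylcyclohex-1-en-1-yl]acetate
Conditions: (R)-o-tolyl oxazaborolidinium triflimide [(3aR)-1-(2-methylphenyl)-3,3-diphenyltetrahydro-1H,3H-pyrrolo[1,2-c][1,3,2]oxazaborole + HNTf2, 20 mol%], CH2Cl2, −40 to −20 °C
Reagents that add atoms: none
Why: The cationic oxazaborolidinium binds the formyl oxygen of 3 (s-trans enal) and lowers its LUMO, and diene 7 adds in a concerted, asynchronous [4+2] cycloaddition that forms ring bonds C3–C4 and C5–C6 of 8 suprafacially on both partners. The closest known reaction type is the oxazaborolidinium-catalysed enantioselective Diels–Alder reaction of 2-substituted acroleins with 2-substituted butadienes. The cyclohexene ring is closed intermolecularly by this [4π+2π] cycloaddition, not by cyclization of a chain. The relative configuration of the new stereocenters C4 and C5 (methyl cis to bromine, formyl trans to bromine) follows from the E geometry of 3, and their absolute configuration is set by the catalyst, whose aryl group covers one face of the bound enal so that the diene adds to the Re face of C2 of 3 (catalyst antipode chosen by the accepted pretransition-state model for 2-substituted acroleins). The step needs 1,4 ("para") regioselectivity, which the 2-alkyl group of 7 secures because the diene terminus next to it has the larger HOMO coefficient and bonds to the bromine-bearing beta carbon; endo/exo selectivity is irrelevant because both diene termini are CH2.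

Step 4
Reactants: 8 methyl 2-[(4R,5S)-5-bromo-4-formyl-4-methylcyclohex-1-en-1-yl]acetate
Product: 10 methyl 2-[(4S,5S)-5-bromo-4-hydroxy-4-methylcyclohex-1-en-1-yl]acetate, via tertiary formate 9 (not isolated)
Conditions: Me3SiOOSiMe3, Me3SiOTf (10 mol%), CH2Cl2, −30 to 0 °C; then MeOH, rt; aq. Na2S2O3 work-up
Reagents that add atoms: bis(trimethylsilyl) peroxide, C[Si](C)(C)OO[Si](C)(C)C
Why: In this Baeyer–Villiger oxidation the silyl peroxide adds to the Lewis-acid-activated formyl group and the quaternary carbon migrates to oxygen with retention, the non-peracid oxidant should leave the ring alkene untouched, and acid-catalysed methanolysis of the formate (no base, hence no epoxide from the bromohydrin) frees the tertiary alcohol.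

Step 5
Reactants: 10 methyl 2-[(4S,5S)-5-bromo-4-hydroxy-4-methylcyclohex-1-en-1-yl]acetate
Product: 11 methyl 2-[(4S,5S)-5-bromo-4-chloro-4-methylcyclohex-1-en-1-yl]acetate
Conditions: Me2C=C(Cl)NMe2, CH2Cl2, 0 °C to rt
Reagents that add atoms: 1-chloro-N,N,2-trimethylprop-1-en-1-amine, CC(C)=C(Cl)N(C)C
Why: In this neutral deoxychlorination the alcohol adds to the chloroenamine, the alkoxyiminium ionises with anchimeric assistance from the anti C–Br bond (the diaxial half-chair is accessible while C1 is still sp2), and chloride opens the bromonium ion at the tertiary carbon anti to bromine, so C4 should be substituted with net retention (chlorine trans to bromine).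

Step 6
Reactants: 11 methyl 2-[(4S,5S)-5-bromo-4-chloro-4-methylcyclohex-1-en-1-yl]acetate
Product: 12 methyl 2-[(1R,3S,4S)-3-bromo-4-chloro-4-methylcyclohexyl]acetate
Conditions: H2 (1 atm), [Ir(cod)(PCy3)(py)]PF6 (5 mol%), CH2Cl2, 0 °C
Reagents that add atoms: none
Why: Homogeneous hydrogenation adds H2 syn from the less hindered face: the cis-vicinal methyl/bromine pair puts an axial group on the upper face in either half-chair, whereas the lower face is clear in the half-chair with equatorial Br and Cl, so hydrogen should enter opposite to bromine and set C1 with the acetate arm cis to bromine, and this catalyst does not cleave alkyl halides.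

Step 7
Reactants: 12 methyl 2-[(1R,3S,4S)-3-bromo-4-chloro-4-methylcyclohexyl]acetate; 13 1-bromo-3-methylbut-2-ene
Product: 14 methyl 2-[(1S,3S,4S)-3-bromo-4-chloro-4-methylcyclohexyl]-5-methylhex-4-enoate (both epimers at C2)
Conditions: LiN(iPr)2, THF, −78 °C; then 13, −78 to −30 °C
Reagents that add atoms: none
Why: Ester enolate alkylation (SN2 on the allylic bromide) attaches the prenyl group; the ring halides are both equatorial, have no anti-periplanar hydrogen and should survive the cold amide base, and the new center needs no control.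

Step 8
Reactants: 14 methyl 2-[(1S,3S,4S)-3-bromo-4-chloro-4-methylcyclohexyl]-5-methylhex-4-enoate
Product: 16 3-[(1S,3S,4S)-3-bromo-4-chloro-4-methylcyclohexyl]-6-methylhept-5-en-2-one, via alpha-silyl ketone 15 (not isolated)
Conditions: Me3SiCH2Li (2.5 equiv), pentane–THF, 0 °C to rt; then MeOH
Reagents that add atoms: (trimethylsilyl)methyllithium, [Li]C[Si](C)(C)C
Why: In this one-flask conversion of an ester into a methyl ketone the organolithium adds once, the alpha-silyl ketone formed is deprotonated at once to an enolate that resists a second addition, and the methanol quench removes silicon.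

Step 9
Reactants: 16 3-[(1S,3S,4S)-3-bromo-4-chloro-4-methylcyclohexyl]-6-methylhept-5-en-2-one
Product: 17 3-[(1S,3S,4S)-3-bromo-4-chloro-4-methylcyclohexyl]-4-[(2S)-3,3-dimethyloxiran-2-yl]butan-2-one
Conditions: 1,2:4,5-di-O-isopropylidene-β-L-erythro-2,3-hexodiulo-2,6-pyranose (ent-Shi ketone, 30 mol%), Oxone (2KHSO5·KHSO4·K2SO4), K2CO3, Bu4NHSO4, MeCN–CH2(OMe)2/aq. Na2B4O7 buffer, 0 °C
Reagents that add atoms: potassium peroxymonosulfate, [K+].[O-]S(=O)(=O)OO
Why: In the Shi epoxidation the chiral dioxirane formed in situ transfers oxygen to the only remaining alkene through a spiro transition state, so the (S)-epoxide carbon is set by the reagent alone (ketone antipode chosen by that model), independently of the remote ring stereocenters.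

Step 10
Reactants: 17 3-[(1S,3S,4S)-3-bromo-4-chloro-4-methylcyclohexyl]-4-[(2S)-3,3-dimethyloxiran-2-yl]butan-2-one
Product: 18 (5R)-5-bromo-3-[(1S,3S,4S)-3-bromo-4-chloro-4-methylcyclohexyl]-6-hydroxy-6-methylheptan-2-one
Conditions: Li2NiBr4, THF, 0 °C to rt; pH 7 buffer work-up
Reagents that add atoms: dilithium tetrabromonickelate, [Li+].[Li+].[Ni+2].[Br-].[Br-].[Br-].[Br-]
Why: The soft bromide of this reagent opens the trisubstituted epoxide by SN2 attack at its less substituted carbon with inversion, which should give the (R)-bromide next to a tertiary alcohol (regioselective halide opening of an epoxide).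

Step 11
Reactants: 18 (5R)-5-bromo-3-[(1S,3S,4S)-3-bromo-4-chloro-4-methylcyclohexyl]-6-hydroxy-6-methylheptan-2-one
Product: 20 laucapyranoid A, via cyclic hemiketal 19 (not isolated)
Conditions: pyridinium p-toluenesulfonate (10 mol%), 4 Å molecular sieves, benzene, 60 °C; Et3N quench
Reagents that add atoms: none
Why: In this acid-catalysed cyclodehydration of a delta-hydroxy ketone the tertiary hydroxyl adds to the ketone, then water and the proton at C5 are lost to give the more substituted endocyclic enol ether, so both C5 epimers converge and no stereocenter is touched.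

Compound list
1 | methacrolein (2-methylprop-2-enal) | CC(=C)C=O | starting material
2 | 2,3-dibromo-2-methylpropanal | O=CC(C)(Br)CBr | intermediate
3 | (E)-3-bromo-2-methylprop-2-enal | O=C/C(C)=C/Br | intermediate
4 | buta-2,3-dien-1-ol | OCC=C=C | starting material
5 | trimethyl orthoacetate (1,1,1-trimethoxyethane) | CC(OC)(OC)OC | starting material
6 | 1-(buta-2,3-dien-1-yloxy)-1-methoxyethene | C=C(OC)OCC=C=C | intermediate
7 | methyl 3-methylidenepent-4-enoate | COC(=O)CC(=C)C=C | intermediate
8 | methyl 2-[(4R,5S)-5-bromo-4-formyl-4-methylcyclohex-1-en-1-yl]acetate | COC(=O)CC1=CC[C@](C)(C=O)[C@@H](Br)C1 | intermediate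
9 | methyl 2-[(4S,5S)-5-bromo-4-(formyloxy)-4-methylcyclohex-1-en-1-yl]acetate | COC(=O)CC1=CC[C@](C)(OC=O)[C@@H](Br)C1 | intermediate
10 | methyl 2-[(4S,5S)-5-bromo-4-hydroxy-4-methylcyclohex-1-en-1-yl]acetate | COC(=O)CC1=CC[C@](C)(O)[C@@H](Br)C1 | intermediate
11 | methyl 2-[(4S,5S)-5-bromo-4-chloro-4-methylcyclohex-1-en-1-yl]acetate | COC(=O)CC1=CC[C@](C)(Cl)[C@@H](Br)C1 | intermediate
12 | methyl 2-[(1R,3S,4S)-3-bromo-4-chloro-4-methylcyclohexyl]acetate | COC(=O)C[C@H]1CC[C@](C)(Cl)[C@@H](Br)C1 | intermediate
13 | 1-bromo-3-methylbut-2-ene (prenyl bromide) | CC(C)=CCBr | starting material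
14 | methyl 2-[(1S,3S,4S)-3-bromo-4-chloro-4-methylcyclohexyl]-5-methylhex-4-enoate (both epimers at C2) | COC(=O)C(CC=C(C)C)[C@H]1CC[C@](C)(Cl)[C@@H](Br)C1 | intermediate
15 | 3-[(1S,3S,4S)-3-bromo-4-chloro-4-methylcyclohexyl]-6-methyl-1-(trimethylsilyl)hept-5-en-2-one (present as its lithium enolate) | C[Si](C)(C)CC(=O)C(CC=C(C)C)[C@H]1CC[C@](C)(Cl)[C@@H](Br)C1 | intermediate
16 | 3-[(1S,3S,4S)-3-bromo-4-chloro-4-methylcyclohexyl]-6-methylhept-5-en-2-one | CC(=O)C(CC=C(C)C)[C@H]1CC[C@](C)(Cl)[C@@H](Br)C1 | intermediate
17 | 3-[(1S,3S,4S)-3-bromo-4-chloro-4-methylcyclohexyl]-4-[(2S)-3,3-dimethyloxiran-2-yl]butan-2-one | CC(=O)C(C[C@@H]1OC1(C)C)[C@H]2CC[C@](C)(Cl)[C@@H](Br)C2 | intermediate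
18 | (5R)-5-bromo-3-[(1S,3S,4S)-3-bromo-4-chloro-4-methylcyclohexyl]-6-hydroxy-6-methylheptan-2-one | CC(=O)C(C[C@@H](Br)C(C)(C)O)[C@H]1CC[C@](C)(Cl)[C@@H](Br)C1 | intermediate
19 | (5R)-5-bromo-3-[(1S,3S,4S)-3-bromo-4-chloro-4-methylcyclohexyl]-2,6,6-trimethyloxan-2-ol | CC1(O)OC(C)(C)[C@H](Br)CC1[C@H]2CC[C@](C)(Cl)[C@@H](Br)C2 | intermediate
20 | laucapyranoid A, (3R)-3-bromo-5-[(1S,3S,4S)-3-bromo-4-chloro-4-methylcyclohexyl]-2,2,6-trimethyl-3,4-dihydro-2H-pyran | CC1=C([C@H]2CC[C@](C)(Cl)[C@@H](Br)C2)C[C@@H](Br)C(C)(C)O1 | target

Total step count: 11. Longest linear sequence: 10 steps (steps 2 to 11; equally step 1 followed by steps 3 to 11).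

Steps most likely to fail

Step 3. The beta-brominated, alpha-methylated enal may react too slowly on the catalyst, the ester of 7 may sequester the boron cation, or the enantiofacial discrimination may be insufficient. The fallback replaces asymmetric catalysis by resolution. It sets out from 7 and 3: cycloaddition promoted by stoichiometric EtAlCl2 (CH2Cl2, −78 °C) should give the racemic adduct, racemic methyl 2-[(4RS,5SR)-5-bromo-4-formyl-4-methylcyclohex-1-en-1-yl]acetate F1. Condensation with (1R,2R)-N,N'-dimethyl-1,2-diphenylethane-1,2-diamine (Et2O, 4 Å molecular sieves) gives two diastereomeric imidazolidines that are separated by chromatography. The one derived from the (4R,5S) aldehyde, methyl 2-[(4R,5S)-5-bromo-4-[(4R,5R)-1,3-dimethyl-4,5-diphenylimidazolidin-2-yl]-4-methylcyclohex-1-en-1-yl]acetate F2, is hydrolysed with dilute aqueous HCl in Et2O, which returns to the route at 8.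

Step 6. Without a directing group, hydrogen may be delivered to the wrong face of the ring alkene. The fallback puts a hydroxyl-directed hydrogenation before the chlorination. It sets out from 10: the same iridium catalyst ([Ir(cod)(PCy3)(py)]PF6, H2, CH2Cl2) is bound by the tertiary homoallylic hydroxyl group and should add hydrogen to the face that this group occupies, giving methyl 2-[(1R,3S,4S)-3-bromo-4-hydroxy-4-methylcyclohexyl]acetate F3. Treatment with Me2C=C(Cl)NMe2 in CH2Cl2 then returns to the route at 12. The price is a substitution on a conformationally biased ring (Br and OH both equatorial), where retention rests on collapse of the ion pair on the face of departure and not on bromonium participation.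

Step 4. Hydride may migrate in place of the quaternary carbon, or the oxidant may attack the ring alkene. The fallback saturates the ring first and then uses a conventional peracid oxidation. It sets out from 8: formyl-directed hydrogenation ([Ir(cod)(PCy3)(py)]PF6, H2, CH2Cl2) should give methyl 2-[(1R,3S,4R)-3-bromo-4-formyl-4-methylcyclohexyl]acetate F4. Oxidation with mCPBA and NaHCO3 in CH2Cl2 gives the formate, methyl 2-[(1R,3S,4S)-3-bromo-4-(formyloxy)-4-methylcyclohexyl]acetate F5. TiCl4 (CH2Cl2, −78 °C) converts the tertiary formate into the chloride, which returns to the route at 12; the same caveat on retention at C4 applies.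

Further compounds
F1 | step 3 | racemic methyl 2-[(4RS,5SR)-5-bromo-4-formyl-4-methylcyclohex-1-en-1-yl]acetate | COC(=O)CC1=CC[C@](C)(C=O)[C@@H](Br)C1.COC(=O)CC1=CC[C@@](C)(C=O)[C@H](Br)C1
F2 | step 3 | methyl 2-[(4R,5S)-5-bromo-4-[(4R,5R)-1,3-dimethyl-4,5-diphenylimidazolidin-2-yl]-4-methylcyclohex-1-en-1-yl]acetate | COC(=O)CC1=CC[C@](C)(C2N(C)[C@H](c3ccccc3)[C@@H](c3ccccc3)N2C)[C@@H](Br)C1
F3 | step 6 | methyl 2-[(1R,3S,4S)-3-bromo-4-hydroxy-4-methylcyclohexyl]acetate | COC(=O)C[C@H]1CC[C@](C)(O)[C@@H](Br)C1
F4 | step 4 | methyl 2-[(1R,3S,4R)-3-bromo-4-formyl-4-methylcyclohexyl]acetate | COC(=O)C[C@H]1CC[C@](C)(C=O)[C@@H](Br)C1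
F5 | step 4 | methyl 2-[(1R,3S,4S)-3-bromo-4-(formyloxy)-4-methylcyclohexyl]acetate | COC(=O)C[C@H]1CC[C@](C)(OC=O)[C@@H](Br)C1
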